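**Plan**

Ring atoms are numbered as in 7-oxabicyclo[2.2.1]heptane: C-1 (bridgehead with CH3), C-2 (CH with the hydroxypentenyl chain), C-3 (quaternary, CH3 and bromochloropentyl chain), C-4 (bridgehead CH), O-7.
Retrosynthesis: the vinyl carbinol goes back to a Sharpless epoxy alcohol and an (E)-enoate, and the CHBr–CMe2Cl unit to a Shi epoxide of an isopropylidene alkene. Then the C-2 chain is cut at the ring (radical conjugate addition), then the O-7–C-1 bond (alkoxymercuration of a cyclohex-3-en-1-ol), and last the bond from C-3 to the first CH2 of its chain.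
Enabling feature: the carbocycle C-1 to C-6 has oxygen at C-4 beside the quaternary C-3 and a methyl at C-1, para to C-4. This is the pattern of 2-methoxy-5-methylbenzoic acid with the carboxyl carbon as the future C-3 methyl, so Birch reduction makes C-3 an amide enolate carbon that takes up the chain while the flat ring becomes a diene encoding both bridgeheads.
Forward order: arene → cyclohexa-1,4-diene with quaternary C-3 (chain joined) → carboxamide to CH3, enol ether to ketone, ketone to alcohol → oxygen bridge and C-2 chain in one flask → enoate, alkene, epoxide, Br, Cl → allylic alcohol, epoxy alcohol, vinyl carbinol.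
Stereochemistry: C-3 from the prolinol-ether auxiliary; C-4 from CBS reduction (reagent control), and C-1 then follows from the bridge geometry; C-2 from exo attack on the bicyclic radical; CHBr from Shi epoxidation and SN2 opening with inversion; the carbinol from Sharpless epoxidation.

Key step: step 2

Assumption: in step 2 the alkyl halide is taken to enter the chelated potassium enolate of the (S)-2-(methoxymethyl)pyrrolidine amide on the face opposite the methoxymethyl arm, giving the (R) quaternary centre drawn; if the sense were reversed, the (R)-auxiliary would be used and nothing else changes.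

**Route**

Step 1
Reactants: 1 2-methoxy-5-methylbenzoic acid; 2 (2S)-2-(methoxymethyl)pyrrolidine
Product: 4 [(2S)-2-(methoxymethyl)pyrrolidin-1-yl](2-methoxy-5-methylphenyl)methanone, via acid chloride 3 (not isolated)
Conditions: (COCl)2, DMF (cat.), CH2Cl2, 0 to 23 °C; then 2, Et3N, CH2Cl2, 0 °C
Reagents that add atoms: none
Why: Acid chloride formation followed by N-acylation of the secondary amine should install the chiral auxiliary without creating a stereocenter.

Step 2
Reactants: 4 [(2S)-2-(methoxymethyl)pyrrolidin-1-yl](2-methoxy-5-methylphenyl)methanone; 5 2-(2-bromoethyl)-1,3-dioxolane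
Product: 7 [(1R)-1-[2-(1,3-dioxolan-2-yl)ethyl]-2-methoxy-5-methylcyclohexa-2,5-dien-1-yl][(2S)-2-(methoxymethyl)pyrrolidin-1-yl]methanone, via potassium amide enolate 6 (not isolated)
Conditions: K (2.1 equiv), NH3(l)–THF, t-BuOH (1 equiv), −78 °C; then 5, −78 to −33 °C; NH4Cl
Reagents that add atoms: none
Why: Two electrons from potassium and one proton from t-BuOH (delivered para to the carbonyl) convert the benzamide into the cross-conjugated potassium amide enolate 6, which is alkylated at its α-carbon, the former ipso carbon, by the primary bromide 5 in an SN2 reaction, so the bond between the future quaternary ring carbon and the first CH2 of the halogenated chain is formed. The closest known reaction type is the asymmetric Birch reduction–alkylation of 2-methoxybenzamides of 2-(methoxymethyl)pyrrolidine, which accepts unactivated primary halides. No ring is closed; the arene becomes a cyclohexa-1,4-diene whose enol ether marks the future oxygenated bridgehead C-4 and whose methyl-substituted alkene marks C-1 and C-2. The one new stereocenter is controlled by the auxiliary: the ring methoxy group fixes the enolate geometry by chelating potassium together with the enolate oxygen and the methoxymethyl arm, so one face is closed and the halide should enter from the other. The step needs alkylation at the α-carbon (not at the γ-carbons or at oxygen) and no over-reduction; the first follows from the largest coefficient of the dienolate at the amide-bearing carbon, the second from the single equivalent of t-BuOH and from the enolate charge, which stops further electron uptake. The bromide and its acetal are not exposed to dissolved metal because 5 is added only after the potassium has been consumed.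

Step 3
Reactants: 7 [(1R)-1-[2-(1,3-dioxolan-2-yl)ethyl]-2-methoxy-5-methylcyclohexa-2,5-dien-1-yl][(2S)-2-(methoxymethyl)pyrrolidin-1-yl]methanone
Product: 8 [(1S)-1-[2-(1,3-dioxolan-2-yl)ethyl]-2-methoxy-5-methylcyclohexa-2,5-dien-1-yl]methanol
Conditions: LiH2NBH3 (from BH3·NH3 and lithium diisopropylamide), THF, 0 to 23 °C
Reagents that add atoms: none
Why: Lithium amidotrihydroborate reduces tertiary amides, α-quaternary ones included, to primary alcohols with C–N cleavage, which should free the auxiliary and leave the enol ether, the acetal and the quaternary center untouched.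

Step 4
Reactants: 8 [(1S)-1-[2-(1,3-dioxolan-2-yl)ethyl]-2-methoxy-5-methylcyclohexa-2,5-dien-1-yl]methanol
Product: 9 [(1S)-1-[2-(1,3-dioxolan-2-yl)ethyl]-2-methoxy-5-methylcyclohexa-2,5-dien-1-yl]methyl methanesulfonate
Conditions: MsCl, Et3N, CH2Cl2, 0 °C
Reagents that add atoms: methanesulfonyl chloride, CS(=O)(=O)Cl
Why: Sulfonylation of the primary alcohol under basic conditions, which the acid-labile enol ether tolerates.

Step 5
Reactants: 9 [(1S)-1-[2-(1,3-dioxolan-2-yl)ethyl]-2-methoxy-5-methylcyclohexa-2,5-dien-1-yl]methyl methanesulfonate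
Product: 11 (2S)-2-[2-(1,3-dioxolan-2-yl)ethyl]-2,4-dimethylcyclohex-3-en-1-one, via enol ether 10 (not isolated)
Conditions: LiEt3BH, THF, 0 to 65 °C; then oxalic acid (cat.), THF–H2O, 23 °C
Reagents that add atoms: water, O
Why: SN2 hydride displacement of the neopentyl mesylate by LiEt3BH should give the ring methyl group, and aqueous oxalic acid (the classical hydrolysis of Birch dihydroanisoles) then converts the enol ether into the β,γ-unsaturated ketone, which cannot conjugate because its α-carbon is quaternary, while the dioxolane survives the weak acid.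

Step 6
Reactants: 11 (2S)-2-[2-(1,3-dioxolan-2-yl)ethyl]-2,4-dimethylcyclohex-3-en-1-one
Product: 12 (1S,2S)-2-[2-(1,3-dioxolan-2-yl)ethyl]-2,4-dimethylcyclohex-3-en-1-ol
Conditions: (R)-2-methyl-CBS-oxazaborolidine (0.2 equiv), catecholborane, toluene, −78 to −40 °C
Reagents that add atoms: none
Why: Corey–Bakshi–Shibata reduction under reagent control, in which the quaternary carbon is the large and the CH2 the small ketone substituent, so the (R)-catalyst should deliver hydride to the face of the acetal chain and place the hydroxyl cis to the ring methyl (1S); catecholborane avoids hydroboration of the alkene.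

Step 7
Reactants: 12 (1S,2S)-2-[2-(1,3-dioxolan-2-yl)ethyl]-2,4-dimethylcyclohex-3-en-1-ol
Product: 14 4-[(1R,2S,3S,4S)-3-[2-(1,3-dioxolan-2-yl)ethyl]-1,3-dimethyl-7-oxabicyclo[2.2.1]heptan-2-yl]butan-2-one, via organomercurial 13 (not isolated)
Conditions: Hg(OAc)2, CH2Cl2, 23 °C; then methyl vinyl ketone (excess), NaBH4, CH2Cl2–H2O, 0 °C
Reagents that add atoms: methyl vinyl ketone, CC(=O)C=C
Why: Intramolecular alkoxymercuration (Markovnikov attack of the hydroxyl on the methyl-bearing alkene carbon, anti to mercury) should close the 7-oxabicyclo[2.2.1]heptane and fix C-1 from the carbinol configuration, and borohydride then turns the C–Hg bond into the C-2 radical (Giese reaction), which should add to the enone on the open exo face, syn to the oxygen bridge and away from the endo chain on C-3 and the ethano bridge.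

Step 8
Reactants: 14 4-[(1R,2S,3S,4S)-3-[2-(1,3-dioxolan-2-yl)ethyl]-1,3-dimethyl-7-oxabicyclo[2.2.1]heptan-2-yl]butan-2-one
Product: 15 ethyl (2E)-5-[(1R,2S,3S,4S)-3-[2-(1,3-dioxolan-2-yl)ethyl]-1,3-dimethyl-7-oxabicyclo[2.2.1]heptan-2-yl]-3-methylpent-2-enoate
Conditions: (EtO)2P(O)CH2CO2Et, NaH, THF, 0 to 50 °C
Reagents that add atoms: triethyl phosphonoacetate, CCOC(=O)CP(=O)(OCC)OCC
Why: Horner–Wadsworth–Emmons olefination of the methyl ketone should give the trisubstituted enoate with the (E) isomer expected to predominate for steric reasons, the minor (Z) isomer being removed by chromatography.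

Step 9
Reactants: 15 ethyl (2E)-5-[(1R,2S,3S,4S)-3-[2-(1,3-dioxolan-2-yl)ethyl]-1,3-dimethyl-7-oxabicyclo[2.2.1]heptan-2-yl]-3-methylpent-2-enoate
Product: 16 ethyl (2E)-5-[(1R,2S,3S,4S)-1,3-dimethyl-3-(3-oxopropyl)-7-oxabicyclo[2.2.1]heptan-2-yl]-3-methylpent-2-enoate
Conditions: 1 M HCl, THF, 23 °C
Reagents that add atoms: water, O
Why: Acid hydrolysis of the dioxolane should unmask the aldehyde, the enoate and the bicyclic ether being stable to dilute acid.

Step 10
Reactants: 16 ethyl (2E)-5-[(1R,2S,3S,4S)-1,3-dimethyl-3-(3-oxopropyl)-7-oxabicyclo[2.2.1]heptan-2-yl]-3-methylpent-2-enoate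
Product: 17 ethyl (2E)-5-[(1R,2S,3S,4S)-1,3-dimethyl-3-(4-methylpent-3-en-1-yl)-7-oxabicyclo[2.2.1]heptan-2-yl]-3-methylpent-2-enoate
Conditions: i-PrPPh3I, n-BuLi, THF, 0 °C; then 16, −78 to 0 °C
Reagents that add atoms: isopropyltriphenylphosphonium iodide, CC(C)[P+](c1ccccc1)(c1ccccc1)c1ccccc1.[I-]
Why: Wittig olefination with the non-stabilised isopropylidene ylide should convert the aldehyde into the trisubstituted alkene, since at low temperature the aldehyde reacts far faster than the β,β-disubstituted enoate.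

Step 11
Reactants: 17 ethyl (2E)-5-[(1R,2S,3S,4S)-1,3-dimethyl-3-(4-methylpent-3-en-1-yl)-7-oxabicyclo[2.2.1]heptan-2-yl]-3-methylpent-2-enoate
Product: 18 ethyl (2E)-5-[(1R,2S,3S,4S)-3-[2-[(2R)-3,3-dimethyloxiran-2-yl]ethyl]-1,3-dimethyl-7-oxabicyclo[2.2.1]heptan-2-yl]-3-methylpent-2-enoate
Conditions: D-fructose-derived Shi ketone (0.3 equiv), Oxone (2KHSO5·KHSO4·K2SO4), K2CO3, Bu4NHSO4, MeCN–dimethoxymethane–aq. Na2B4O7 buffer, 0 °C
Reagents that add atoms: potassium peroxymonosulfate (active part of Oxone), [K+].[O-]S(=O)(=O)OO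
Why: Shi epoxidation, in which the chiral dioxirane attacks only the electron-rich trisubstituted alkene (the enoate is inert) through the spiro transition state, should give the (R) epoxide carbon under catalyst control.

Step 12
Reactants: 18 ethyl (2E)-5-[(1R,2S,3S,4S)-3-[2-[(2R)-3,3-dimethyloxiran-2-yl]ethyl]-1,3-dimethyl-7-oxabicyclo[2.2.1]heptan-2-yl]-3-methylpent-2-enoate
Product: 19 ethyl (2E)-5-[(1R,2S,3S,4S)-3-[(3S)-3-bromo-4-hydroxy-4-methylpentyl]-1,3-dimethyl-7-oxabicyclo[2.2.1]heptan-2-yl]-3-methylpent-2-enoate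
Conditions: Li2NiBr4, THF, 0 to 23 °C
Reagents that add atoms: dilithium tetrabromonickelate, [Li+].[Li+].[Ni+2].[Br-].[Br-].[Br-].[Br-]
Why: Soft nucleophilic bromide should open the epoxide by SN2 attack at the less substituted carbon with inversion, giving the (S) secondary bromide and the tertiary alcohol.

Step 13
Reactants: 19 ethyl (2E)-5-[(1R,2S,3S,4S)-3-[(3S)-3-bromo-4-hydroxy-4-methylpentyl]-1,3-dimethyl-7-oxabicyclo[2.2.1]heptan-2-yl]-3-methylpent-2-enoate
Product: 20 ethyl (2E)-5-[(1R,2S,3S,4S)-3-[(3S)-3-bromo-4-chloro-4-methylpentyl]-1,3-dimethyl-7-oxabicyclo[2.2.1]heptan-2-yl]-3-methylpent-2-enoate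
Conditions: SOCl2, CH2Cl2, −20 to 0 °C
Reagents that add atoms: thionyl chloride, O=S(Cl)Cl
Why: Deoxychlorination of the tertiary alcohol, in which the chlorosulfite ionises with help of the neighbouring bromine and chloride opens the bromonium ion at the tertiary carbon, so the CHBr stereocenter should keep its configuration.

Step 14
Reactants: 20 ethyl (2E)-5-[(1R,2S,3S,4S)-3-[(3S)-3-bromo-4-chloro-4-methylpentyl]-1,3-dimethyl-7-oxabicyclo[2.2.1]heptan-2-yl]-3-methylpent-2-enoate
Product: 21 (2E)-5-[(1R,2S,3S,4S)-3-[(3S)-3-bromo-4-chloro-4-methylpentyl]-1,3-dimethyl-7-oxabicyclo[2.2.1]heptan-2-yl]-3-methylpent-2-en-1-ol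
Conditions: i-Bu2AlH, CH2Cl2, −78 °C
Reagents that add atoms: none
Why: Low-temperature 1,2-reduction of the enoate with diisobutylaluminium hydride should give the (E)-allylic alcohol without touching the alkyl halides.

Step 15
Reactants: 21 (2E)-5-[(1R,2S,3S,4S)-3-[(3S)-3-bromo-4-chloro-4-methylpentyl]-1,3-dimethyl-7-oxabicyclo[2.2.1]heptan-2-yl]-3-methylpent-2-en-1-ol
Product: 22 [(2S,3S)-3-[2-[(1R,2S,3S,4S)-3-[(3S)-3-bromo-4-chloro-4-methylpentyl]-1,3-dimethyl-7-oxabicyclo[2.2.1]heptan-2-yl]ethyl]-3-methyloxiran-2-yl]methanol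
Conditions: Ti(OiPr)4 (0.1 equiv), L-(+)-diethyl tartrate (0.12 equiv), t-BuOOH, 4 Å molecular sieves, CH2Cl2, −20 °C
Reagents that add atoms: tert-butyl hydroperoxide, CC(C)(C)OO
Why: Sharpless asymmetric epoxidation with L-(+)-diethyl tartrate should deliver oxygen to the face of the (E)-allylic alcohol that gives the (2S,3S) epoxy alcohol, as for geraniol, under reagent control.

Step 16
Reactants: 22 [(2S,3S)-3-[2-[(1R,2S,3S,4S)-3-[(3S)-3-bromo-4-chloro-4-methylpentyl]-1,3-dimethyl-7-oxabicyclo[2.2.1]heptan-2-yl]ethyl]-3-methyloxiran-2-yl]methanol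
Product: 24 (3S)-5-[(1R,2S,3S,4S)-3-[(3S)-3-bromo-4-chloro-4-methylpentyl]-1,3-dimethyl-7-oxabicyclo[2.2.1]heptan-2-yl]-3-methylpent-1-en-3-ol, via epoxy iodide 23 (not isolated)
Conditions: PPh3, I2, imidazole, CH2Cl2, 0 to 23 °C; then H2O
Reagents that add atoms: none
Why: Appel-type iodination gives the 2,3-epoxy iodide, and attack of iodide or phosphine at iodine then opens the epoxide by reductive elimination (the one-flask 1,3-transposition of 2,3-epoxy alcohols to allylic alcohols), so the C–O bond at the tertiary carbon is kept and the carbinol should have the (S) configuration set in step 15.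

**Compound list**

1 | 2-methoxy-5-methylbenzoic acid | COc1ccc(C)cc1C(=O)O | starting material
2 | (2S)-2-(methoxymethyl)pyrrolidine | COC[C@@H]1CCCN1 | starting material
3 | 2-methoxy-5-methylbenzoyl chloride | COc1ccc(C)cc1C(=O)Cl | intermediate
4 | [(2S)-2-(methoxymethyl)pyrrolidin-1-yl](2-methoxy-5-methylphenyl)methanone | COc1ccc(C)cc1C(=O)N1CCC[C@H]1COC | intermediate
5 | 2-(2-bromoethyl)-1,3-dioxolane | BrCCC1OCCO1 | starting material
6 | potassium (6-methoxy-3-methylcyclohexa-2,5-dien-1-ylidene)[(2S)-2-(methoxymethyl)pyrrolidin-1-yl]methanolate | COC1=CCC(C)=CC1=C([O-])N1CCC[C@H]1COC.[K+] | intermediate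
7 | [(1R)-1-[2-(1,3-dioxolan-2-yl)ethyl]-2-methoxy-5-methylcyclohexa-2,5-dien-1-yl][(2S)-2-(methoxymethyl)pyrrolidin-1-yl]methanone | COC1=CCC(C)=C[C@@]1(CCC2OCCO2)C(=O)N3CCC[C@H]3COC | intermediate
8 | [(1S)-1-[2-(1,3-dioxolan-2-yl)ethyl]-2-methoxy-5-methylcyclohexa-2,5-dien-1-yl]methanol | COC1=CCC(C)=C[C@@]1(CCC2OCCO2)CO | intermediate
9 | [(1S)-1-[2-(1,3-dioxolan-2-yl)ethyl]-2-methoxy-5-methylcyclohexa-2,5-dien-1-yl]methyl methanesulfonate | COC1=CCC(C)=C[C@@]1(CCC2OCCO2)COS(C)(=O)=O | intermediate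
10 | 2-[2-[(1S)-2-methoxy-1,5-dimethylcyclohexa-2,5-dien-1-yl]ethyl]-1,3-dioxolane | COC1=CCC(C)=C[C@@]1(CCC2OCCO2)C | intermediate
11 | (2S)-2-[2-(1,3-dioxolan-2-yl)ethyl]-2,4-dimethylcyclohex-3-en-1-one | O=C1CCC(C)=C[C@]1(C)CCC2OCCO2 | intermediate
12 | (1S,2S)-2-[2-(1,3-dioxolan-2-yl)ethyl]-2,4-dimethylcyclohex-3-en-1-ol | O[C@H]1CCC(C)=C[C@]1(C)CCC2OCCO2 | intermediate
13 | (acetato)[(1R,2R,3R,4S)-3-[2-(1,3-dioxolan-2-yl)ethyl]-1,3-dimethyl-7-oxabicyclo[2.2.1]heptan-2-yl]mercury (C–Hg endo) | CC(=O)O[Hg][C@@H]1[C@](C)(CCC3OCCO3)[C@@H]2CC[C@@]1(C)O2 | intermediate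
14 | 4-[(1R,2S,3S,4S)-3-[2-(1,3-dioxolan-2-yl)ethyl]-1,3-dimethyl-7-oxabicyclo[2.2.1]heptan-2-yl]butan-2-one | CC(=O)CC[C@H]1[C@](C)(CCC3OCCO3)[C@@H]2CC[C@@]1(C)O2 | intermediate
15 | ethyl (2E)-5-[(1R,2S,3S,4S)-3-[2-(1,3-dioxolan-2-yl)ethyl]-1,3-dimethyl-7-oxabicyclo[2.2.1]heptan-2-yl]-3-methylpent-2-enoate | CCOC(=O)/C=C(\C)CC[C@H]1[C@](C)(CCC3OCCO3)[C@@H]2CC[C@@]1(C)O2 | intermediate
16 | ethyl (2E)-5-[(1R,2S,3S,4S)-1,3-dimethyl-3-(3-oxopropyl)-7-oxabicyclo[2.2.1]heptan-2-yl]-3-methylpent-2-enoate | CCOC(=O)/C=C(\C)CC[C@H]1[C@](C)(CCC=O)[C@@H]2CC[C@@]1(C)O2 | intermediate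
17 | ethyl (2E)-5-[(1R,2S,3S,4S)-1,3-dimethyl-3-(4-methylpent-3-en-1-yl)-7-oxabicyclo[2.2.1]heptan-2-yl]-3-methylpent-2-enoate | CCOC(=O)/C=C(\C)CC[C@H]1[C@](C)(CCC=C(C)C)[C@@H]2CC[C@@]1(C)O2 | intermediate
18 | ethyl (2E)-5-[(1R,2S,3S,4S)-3-[2-[(2R)-3,3-dimethyloxiran-2-yl]ethyl]-1,3-dimethyl-7-oxabicyclo[2.2.1]heptan-2-yl]-3-methylpent-2-enoate | CCOC(=O)/C=C(\C)CC[C@H]1[C@](C)(CC[C@H]3OC3(C)C)[C@@H]2CC[C@@]1(C)O2 | intermediate
19 | ethyl (2E)-5-[(1R,2S,3S,4S)-3-[(3S)-3-bromo-4-hydroxy-4-methylpentyl]-1,3-dimethyl-7-oxabicyclo[2.2.1]heptan-2-yl]-3-methylpent-2-enoate | CCOC(=O)/C=C(\C)CC[C@H]1[C@](C)(CC[C@H](Br)C(C)(C)O)[C@@H]2CC[C@@]1(C)O2 | intermediate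
20 | ethyl (2E)-5-[(1R,2S,3S,4S)-3-[(3S)-3-bromo-4-chloro-4-methylpentyl]-1,3-dimethyl-7-oxabicyclo[2.2.1]heptan-2-yl]-3-methylpent-2-enoate | CCOC(=O)/C=C(\C)CC[C@H]1[C@](C)(CC[C@H](Br)C(C)(C)Cl)[C@@H]2CC[C@@]1(C)O2 | intermediate
21 | (2E)-5-[(1R,2S,3S,4S)-3-[(3S)-3-bromo-4-chloro-4-methylpentyl]-1,3-dimethyl-7-oxabicyclo[2.2.1]heptan-2-yl]-3-methylpent-2-en-1-ol | OC/C=C(\C)CC[C@H]1[C@](C)(CC[C@H](Br)C(C)(C)Cl)[C@@H]2CC[C@@]1(C)O2 | intermediate
22 | [(2S,3S)-3-[2-[(1R,2S,3S,4S)-3-[(3S)-3-bromo-4-chloro-4-methylpentyl]-1,3-dimethyl-7-oxabicyclo[2.2.1]heptan-2-yl]ethyl]-3-methyloxiran-2-yl]methanol | OC[C@@H]1O[C@@]1(C)CC[C@H]2[C@](C)(CC[C@H](Br)C(C)(C)Cl)[C@@H]3CC[C@@]2(C)O3 | intermediate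
23 | (2R,3S)-3-[2-[(1R,2S,3S,4S)-3-[(3S)-3-bromo-4-chloro-4-methylpentyl]-1,3-dimethyl-7-oxabicyclo[2.2.1]heptan-2-yl]ethyl]-2-(iodomethyl)-3-methyloxirane | IC[C@@H]1O[C@@]1(C)CC[C@H]2[C@](C)(CC[C@H](Br)C(C)(C)Cl)[C@@H]3CC[C@@]2(C)O3 | intermediate
24 | (3S)-5-[(1R,2S,3S,4S)-3-[(3S)-3-bromo-4-chloro-4-methylpentyl]-1,3-dimethyl-7-oxabicyclo[2.2.1]heptan-2-yl]-3-methylpent-1-en-3-ol | C=C[C@@](C)(O)CC[C@H]1[C@](C)(CC[C@H](Br)C(C)(C)Cl)[C@@H]2CC[C@@]1(C)O2 | target

Total step count: 16. Longest linear sequence: 16 steps (1 to 24).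

**Steps most likely to fail**

Step 7. The hydride may capture the organomercurial or the ring radical before the C–C bond forms, borohydride may reduce the enone and the product ketone, and exo facial selectivity at the ring radical may be incomplete. Fallback: from 12, cyclisation with N-(phenylseleno)phthalimide and camphorsulfonic acid (cat.) in CH2Cl2 should give the isolable endo selenide 2-[2-[(1R,2R,3R,4S)-1,3-dimethyl-2-(phenylselanyl)-7-oxabicyclo[2.2.1]heptan-3-yl]ethyl]-1,3-dioxolane F1. The same ring radical is then generated from F1 with Bu3SnH and AIBN (slow addition, benzene, 80 °C) in the presence of methyl vinyl ketone, a chain that keeps the hydride concentration low and uses no borohydride. This returns to the route at 14.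

Step 5. The doubly allylic neopentyl mesylate may ionise with vinyl migration and ring expansion, or hydride may attack sulfur instead of carbon. Fallback: from 7, the order is changed so that the displacement runs on a cyclohexenol and not on the cyclohexa-2,5-diene.
- Oxalic acid in THF–H2O should give the keto amide (2R)-2-[2-(1,3-dioxolan-2-yl)ethyl]-2-[[(2S)-2-(methoxymethyl)pyrrolidin-1-yl]carbonyl]-4-methylcyclohex-3-en-1-one F2.
- Reduction with the (R)-CBS catalyst and catecholborane should give the hydroxy amide [(1R,6S)-1-[2-(1,3-dioxolan-2-yl)ethyl]-6-hydroxy-3-methylcyclohex-2-en-1-yl][(2S)-2-(methoxymethyl)pyrrolidin-1-yl]methanone F3.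
- LiH2NBH3 should give the diol (1S,2S)-2-[2-(1,3-dioxolan-2-yl)ethyl]-2-(hydroxymethyl)-4-methylcyclohex-3-en-1-ol F4.
- TsCl in pyridine should sulfonylate the primary hydroxyl selectively to [(1S,6S)-1-[2-(1,3-dioxolan-2-yl)ethyl]-6-hydroxy-3-methylcyclohex-2-en-1-yl]methyl 4-methylbenzenesulfonate F5.
- LiEt3BH in THF then returns to the route at 12.

Step 16. Iodide or phosphine may strip the vicinal bromide and chloride, or the epoxy iodide may fail to open cleanly in the one-flask procedure. Fallback: from 22, oxidation with Dess–Martin periodinane (NaHCO3, CH2Cl2) should give the epoxy aldehyde (2R,3S)-3-[2-[(1R,2S,3S,4S)-3-[(3S)-3-bromo-4-chloro-4-methylpentyl]-1,3-dimethyl-7-oxabicyclo[2.2.1]heptan-2-yl]ethyl]-3-methyloxirane-2-carbaldehyde F6. Wharton transposition (N2H4·H2O, AcOH cat., MeOH, 0 °C) then opens the epoxide through the hydrazone with loss of nitrogen and returns to the route at 24, with the tertiary C–O bond kept.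

Further compounds
F1 | step 7 | 2-[2-[(1R,2R,3R,4S)-1,3-dimethyl-2-(phenylselanyl)-7-oxabicyclo[2.2.1]heptan-3-yl]ethyl]-1,3-dioxolane | c1ccccc1[Se][C@@H]1[C@](C)(CCC3OCCO3)[C@@H]2CC[C@@]1(C)O2
F2 | step 5 | (2R)-2-[2-(1,3-dioxolan-2-yl)ethyl]-2-[[(2S)-2-(methoxymethyl)pyrrolidin-1-yl]carbonyl]-4-methylcyclohex-3-en-1-one | O=C1CCC(C)=C[C@@]1(CCC2OCCO2)C(=O)N3CCC[C@H]3COC
F3 | step 5 | [(1R,6S)-1-[2-(1,3-dioxolan-2-yl)ethyl]-6-hydroxy-3-methylcyclohex-2-en-1-yl][(2S)-2-(methoxymethyl)pyrrolidin-1-yl]methanone | O[C@H]1CCC(C)=C[C@@]1(CCC2OCCO2)C(=O)N3CCC[C@H]3COC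
F4 | step 5 | (1S,2S)-2-[2-(1,3-dioxolan-2-yl)ethyl]-2-(hydroxymethyl)-4-methylcyclohex-3-en-1-ol | O[C@H]1CCC(C)=C[C@@]1(CCC2OCCO2)CO
F5 | step 5 | [(1S,6S)-1-[2-(1,3-dioxolan-2-yl)ethyl]-6-hydroxy-3-methylcyclohex-2-en-1-yl]methyl 4-methylbenzenesulfonate | O[C@H]1CCC(C)=C[C@@]1(CCC2OCCO2)COS(=O)(=O)c1ccc(C)cc1
F6 | step 16 | (2R,3S)-3-[2-[(1R,2S,3S,4S)-3-[(3S)-3-bromo-4-chloro-4-methylpentyl]-1,3-dimethyl-7-oxabicyclo[2.2.1]heptan-2-yl]ethyl]-3-methyloxirane-2-carbaldehyde | O=C[C@@H]1O[C@@]1(C)CC[C@H]2[C@](C)(CC[C@H](Br)C(C)(C)Cl)[C@@H]3CC[C@@]2(C)O3
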